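## Structural features

The target is a 2-acylcyclohexane-1,3-dione (a β-triketone drawn as its C3 enol) with a hydroxyl group on C5. Its C2 acyl group is an unbranched nonanoyl chain ending in a 3,4-dihydroxyphenyl ring, so the carbocycle and the benzene ring are joined through C2–C(=O)–(CH2)8. C5 is the only stereocentre and has no stereogenic neighbour. Its ring arms C4 and C6 differ only in whether they lead to the enol carbon C3 or the ketone carbon C1, and because the enol proton moves between the triketone oxygens, the configuration at C5 is a matter of tautomer, not of a separable enantiomer. The fragile spot is the C5 hydroxyl: it is β to both ring carbonyls, and loss of water followed by tautomerization gives a 2-acylresorcinol irreversibly. The free catechol is sensitive to oxidation and the triketone is acidic and chelating. The real difficulty is to build a ring with oxygen on C1, C3 and C5 and carbon on C2 without passing through a state from which the C5 oxygen can leave: an allylic alcohol beside an enol ether under acid, or a β-acyloxy ketone under base. The key step uses the 1,4 relationship of the acyl carbon on C2 and the oxygen on C5: joined as C(=O)–O they are the lactone unit of a 2-pyranone whose C3–C6 become ring carbons C2–C5, while C1 and C6 come from a ketene acetal that brings C1 at the ketone oxidation level.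

## Logic of the disconnections

**17 from 16.** The two O–CH2Ph bonds of the catechol are cut. The catechol is the most oxidation-sensitive part of 17, so it is uncovered last by a neutral hydrogenolysis that needs only filtration. Every earlier step then works on a lipophilic, non-phenolic substrate. The demand is that hydrogen on palladium leaves the enolized triketone and the C5 hydroxyl alone.

**16 from 14 through 15.** The C1 and C3 carbonyl groups are taken back to a dimethyl ketal and a silyl enol ether (C3O–Si and the two C1–OMe bonds). With both masked, C2 carries a hydrogen and one ketone, which is what the preceding acyl transfer can deliver. The demand is an order of events. In 14 the C5 hydroxyl is allylic to the C3 enol ether, and acid would ionize it (the situation of a Stork–Danheiser transposition) and lead to aromatization. The enol ether must therefore go first and without acid, which is why the C3 oxygen sits on silicon and not on a methyl group. Only then may acid open the ketal of 15.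

**14 from 7 and 11 through 12 and 13.** The bond between the acyl carbon and the first chain carbon is cut, and the acyl carbon is joined to the C5 oxygen as a lactone. The side chain leaves as a primary bromide. The ring becomes a bicycle in which the future C2–H is a bridgehead that cannot enolize and the C5 oxygen is an ester oxygen that cannot be eliminated. The demand is addition of exactly one carbon nucleophile to the lactone carbonyl. This is met by passing through amide 12 in the same flask, where the C5 oxygen protects itself as a magnesium alkoxide.

**7 from 5 and 6.** The ring bonds C2–C1 and C5–C6 (target numbering) are cut in a retro-[4+2] sense. Two flat, achiral pieces result, and every ring oxygen is in place at the right oxidation level: the ring oxygen of 5 becomes O5, its carbonyl carbon the acyl carbon, its 4-oxygen O3, and the acetal carbon of 6 becomes C1. The demand is high: an electron-rich diene must accept an electron-rich dienophile with one regiochemistry, at a temperature low enough that 7 does not lose carbon dioxide.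

**5 from 4.** The O–Si bond is cut. The silyl group is put on at the stage of the free vinylogous acid, so no protecting-group exchange is needed later.

**4 from 1 and 2 through 3.** The lactone C–O bond and the C5–C6 bond of the pyranone are cut, leading to the γ-carbon of 1 and the one-carbon ester 2. Both are bulk chemicals. The demand is γ- and not α-acylation of 1, met by its dianion, and lactonization of 3 before it condenses with itself.

**11 from 8 and 9 through 10.** The aryl–CH2 bond is cut. Both pieces are commercial, the chain arrives saturated, and the terminal bromide needed for 13 is carried through the coupling. The demand is that the palladium catalyst reacts with the aryl bromide and not with the alkyl bromide.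

## Other disconnections considered

**Alternative 1:** The cut is the ring bond C1–C2. The precursor is the open-chain β-silyloxy thioester A1, in which C2 is the methylene between two ketones.
- **Forward step:** Soft enolization (MgBr2·OEt2, i-Pr2NEt) would give the magnesium enolate of the 1,3-diketone, whose central carbon attacks the thioester carbonyl in a 6-exo-trig Claisen closure; ethanethiolate leaves and the protected triketone A2 results.
- **In its favour:** It follows the biosynthetic logic, needs no redox adjustment, forms the whole tricarbonyl array in one mild step, and rests on a reaction type with precedent. On precedent it is better than the chosen plan.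
- **Against it here:** A1 has a silyloxy group β to the thioester, so enolization on the wrong side would expel it and start the aromatization that must be avoided. O-acylation to a six-membered enol lactone competes with C-acylation. A1 is a linear chain oxygenated at C1, C3, C5 and C7 that must be built stepwise with the acidic diketone present. Its stereocentre would cost an asymmetric step whose result is erased in A2 by the same tautomerism as in the target.
- **Comparison:** Structurally it closes one ring bond where the cycloaddition forms two. Mechanistically its key step is safer but its substrate is more elimination-prone, whereas the chosen plan keeps the C5 oxygen in a lactone until the chain is attached. A1 would need roughly seven to nine linear steps before the key step against two for the pyranone, so the chosen plan is shorter.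

**Alternative 2:** Both bonds to the acyl carbon are cut, C2–C(acyl) and C(acyl)–Cα. The pieces are the iodoenone A3, the alkylborane A4 and carbon monoxide.
- **Forward step:** Zerovalent palladium (Pd(PPh3)4, K3PO4, CO) would insert into the C–I bond of A3, take up CO to an acylpalladium species, and couple with A4 to give the vinylogous ester A5. No ring is formed.
- **In its favour:** It is the most convergent plan. The ring comes from an existing symmetrical dione, and A4 is the debromo analogue of intermediate 10, so the side-chain chemistry is shared (equal on that point). Carbonylative Suzuki–Miyaura coupling of B-alkyl-9-BBN reagents with alkenyl iodides is established, which puts it ahead of the chosen key step on precedent. In A5 the C5 oxygen is not allylic to the enol ether, so the final hydrolysis is uncomplicated (equal to the chosen plan with its silyl enol ether).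
- **Against it here:** The iodide sits on a tetrasubstituted alkene flanked by two oxygenated carbons, where direct alkyl transfer without CO uptake and protodeiodination would compete with carbonylation. The warm basic conditions act on a β-silyloxy ketone that can eliminate. The stereocentre of A3 would need an enantioselective desymmetrization that is lost when A5 is hydrolysed.
- **Comparison:** Structurally it buys the ring instead of making it, which is simpler. Mechanistically it has a selectivity problem (three components in the right order at a hindered centre) where the chosen plan has a reactivity problem. It would take about four steps to A3, one or two to A4, the coupling and three deprotections: nine to ten steps against seven, and a longest linear sequence of about eight against six.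

**Alternative 3:** The cut is the ring bond C5–C6, made as an aldol bond, with the triketone locked in an isoxazole. The precursor is the keto aldehyde A6.
- **Forward step:** Proline (the enantiomer that gives the drawn aldol product, chosen by trial) would condense with the acetyl group of A6, the enamine would add to the aldehyde (6-enolexo-exo-trig), and hydrolysis would give the fused β-hydroxy ketone A7 with the C–O stereocentre set by the catalyst.
- **In its favour:** The isoxazole holds the C2 acyl group and one ring carbonyl in a neutral, non-chelating form through all side-chain work. The aldol step is catalytic and belongs to a known reaction family, ahead of the chosen key step on precedent. N–O cleavage and debenzylation could share one hydrogenation.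
- **Against it here:** The aldehyde of A6 is a heteroarylacetaldehyde, more acidic and more prone to enamine formation than the conjugated methyl ketone that must act as donor, so the catalyst would be drawn to the unproductive site and self-condensation threatens. Dehydration of A7 gives an aromatic hydroxybenzisoxazole, a stronger pull towards water loss than in the target. Ring opening leaves an enaminone that must be hydrolysed beside the same labile hydroxyl. The proline-set stereocentre is erased once C1 and C3 become equivalent.
- **Comparison:** Structurally it forms one ring bond and must first assemble a trisubstituted isoxazole carrying the whole chain. Mechanistically it spends catalyst control on a centre that cannot be kept, which the chosen plan does not. Isoxazole construction, aldehyde arm, aldol, N–O cleavage, hydrolysis and debenzylation add up to ten or more steps, longer than the chosen route.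

Key step: step 3

Assumption: the two ring-enol forms of 17 interconvert by proton transfer through the symmetric enolate, so the (5S) drawing and its mirror image are tautomers of one compound with no configurationally stable enantiomer; the route therefore delivers this equilibrating compound and contains no enantioselective step.

## Route

Step 1
Reactants: 1 methyl acetoacetate (methyl 3-oxobutanoate); 2 methyl formate
Product: 4 4-hydroxy-2H-pyran-2-one, via methyl 3,5-dioxopentanoate 3 (not isolated)
Conditions: 1 (2 equiv), NaH, THF, 0 °C; n-BuLi, 0 °C; 2, −78 → 0 °C; aq. HCl; crude 3, DBU, toluene, 80 °C; aq. HCl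
Reagents that add atoms: none
Why: Crossed Claisen condensation of the γ-carbon of the acetoacetate dianion with the formate ester gives the 1,3,5-tricarbonyl chain; with one equivalent of DBU only the keto-aldehyde part is deprotonated and its Z-enolate oxygen closes onto the ester (6-exo-trig lactonization, loss of methanol), driven by formation of the conjugated 4-hydroxy-2-pyranone. No stereocentre is involved.

Step 2
Reactants: 4 4-hydroxy-2H-pyran-2-one
Product: 5 4-[(tert-butyldimethylsilyl)oxy]-2H-pyran-2-one
Conditions: TBSCl, Et3N, CH2Cl2, 0 °C → rt; filter, concentrate, no aqueous work-up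
Reagents that add atoms: tert-butyl(chloro)dimethylsilane (TBSCl), CC(C)(C)[Si](C)(C)Cl
Why: O-Silylation of the vinylogous acid on O4; silyl transfer between the two oxygens is reversible and the 2-pyranone is the more stable silyl tautomer. Silicon is chosen over methyl because the C3 enol ether of the later intermediates must be cleavable by fluoride and not by acid.

Step 3
Reactants: 5 4-[(tert-butyldimethylsilyl)oxy]-2H-pyran-2-one; 6 1,1-dimethoxyethene
Product: 7 rac-(1R,4R)-5-[(tert-butyldimethylsilyl)oxy]-8,8-dimethoxy-2-oxabicyclo[2.2.2]oct-5-en-3-one
Conditions: 6 (5 equiv), 2,6-di-tert-butyl-4-methylpyridine (5 mol %), CH2Cl2, 1.3 GPa (13 kbar), 20 °C, 72 h; evaporate below 20 °C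
Reagents that add atoms: none
Why: Proposed new method: the electron-rich CH2 terminus of 6 should attack C6 of 5 (the δ-position of the dienyl ester) and the acetal carbon should bond to C3, either in one asynchronous inverse-demand [4+2] event or through an oxocarbenium/dienolate ion pair that collapses at once; the closest known reaction type is the inverse-demand Diels–Alder reaction of 2-pyranones activated at C3 (bromo, sulfonyl, alkoxycarbonyl) with vinyl ethers and ketene acetals, which gives isolable bridged lactones of this regiochemistry, whereas a 4-oxygenated 2-pyranone has not been used in this role. The carbocycle closes by intermolecular [4+2] cycloaddition, suprafacial on both partners, with the O–C(=O) unit kept as a two-atom bridge; in the stepwise limit the second bond forms by 6-exo-trig attack of the dienolate carbon on the oxocarbenium ion. The two new stereocentres are the bridgeheads C1 and C4, and their relative configuration is fixed by the bridge because both bonds must form on one face of the planar pyranone. Both partners are achiral and the dienophile has two identical substituents, so there is no endo/exo or facial question and 7 forms as a racemate. The step needs regioselectivity (CH2 to C6, acetal carbon to C3), site selectivity for C6 over C4, and survival of the adduct. The first follows from the matched polarity of the partners, the second from the silyloxy group, which makes C4 a vinylogous ester carbon, and the third from working at 20 °C, where pressure accelerates the bond-forming process (strongly negative activation volume) but not the retro-[4+2] loss of CO2. The silyloxy group is a weaker π-donor than methoxy, so the diene is no poorer than necessary, and the hindered pyridine keeps traces of acid from polymerizing 6.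

Step 4
Reactants: 8 8-bromooct-1-ene; 9 4-bromo-1,2-bis(benzyloxy)benzene
Product: 11 1,2-bis(benzyloxy)-4-(8-bromooctyl)benzene, via 9-(8-bromooctyl)-9-borabicyclo[3.3.1]nonane 10 (not isolated)
Conditions: 8, 9-BBN, THF, 0 °C → rt; then 9, Pd(dppf)Cl2 (3 mol %), 3 M aq. K3PO4, DMF, 50 °C
Reagents that add atoms: none
Why: 9-BBN adds to the terminal alkene with boron on C1 (anti-Markovnikov hydroboration) and B-alkyl Suzuki–Miyaura coupling forms the aryl–CH2 bond. Zerovalent palladium bearing dppf inserts into the aryl C–Br bond but not into an unactivated primary alkyl C–Br bond, and phosphate is too weak a nucleophile to displace bromide at 50 °C.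

Step 5
Reactants: 7 rac-(1R,4R)-5-[(tert-butyldimethylsilyl)oxy]-8,8-dimethoxy-2-oxabicyclo[2.2.2]oct-5-en-3-one; 11 1,2-bis(benzyloxy)-4-(8-bromooctyl)benzene
Product: 14 rac-9-[3,4-bis(benzyloxy)phenyl]-1-{(1S,4R)-2-[(tert-butyldimethylsilyl)oxy]-4-hydroxy-6,6-dimethoxycyclohex-2-en-1-yl}nonan-1-one (acyl and hydroxyl cis), via chloromagnesium alkoxide of the Weinreb amide 12 (not isolated), via 8-aryloctylmagnesium bromide 13 (not isolated)
Conditions: MeNHOMe·HCl (1.3 equiv), i-PrMgCl (2.6 equiv), THF, −20 °C; 7, −20 → 0 °C; then 13 [from 11 (1.8 equiv), Mg, THF, 35 °C], 0 °C → rt; pH 7 phosphate buffer, 0 °C; Et3N-deactivated SiO2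
Reagents that add atoms: none
Why: The chloromagnesium amide made in the flask opens the strained bridged lactone by acyl substitution (Weinreb aminolysis); the bridgehead C–H beside the carbonyl cannot enolize, and the C5 oxygen is released as a magnesium alkoxide that protects itself. The primary Grignard reagent 13 then adds once to the N-methoxy-N-methylamide, whose five-membered magnesium chelate holds the tetrahedral adduct until the neutral quench (Weinreb ketone synthesis). Both stereocentres of 7 are untouched, so acyl and hydroxyl stay cis, and acid is excluded because the C5 hydroxyl is now allylic to the silyl enol ether.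

Step 6
Reactants: 14 rac-9-[3,4-bis(benzyloxy)phenyl]-1-{(1S,4R)-2-[(tert-butyldimethylsilyl)oxy]-4-hydroxy-6,6-dimethoxycyclohex-2-en-1-yl}nonan-1-one
Product: 16 2-{9-[3,4-bis(benzyloxy)phenyl]nonanoyl}-3,5-dihydroxycyclohex-2-en-1-one, via 9-[3,4-bis(benzyloxy)phenyl]-1-(4-hydroxy-2,2-dimethoxy-6-oxocyclohexyl)nonan-1-one 15 (not isolated)
Conditions: TBAF (1.2 equiv), AcOH (1.5 equiv), THF, 0 °C; then 1 M aq. HCl, THF, 0 °C → rt
Reagents that add atoms: water, O
Why: Fluoride attacks silicon and the buffered enolate is protonated to the C3 ketone, so the enol ether disappears without acid while the C5 hydroxyl is still allylic to it; this avoids the Stork–Danheiser-type ionization that would end in loss of water and aromatization. Aqueous acid then hydrolyses the dimethyl ketal (acetal hydrolysis, assisted by the enolized β-diketone), and the triketone enol that forms keeps C4 and C6 from enolizing, which protects the β-hydroxyl. The C1 stereocentre of 14 vanishes and C5 becomes the tautomer-dependent centre.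

Step 7
Reactants: 16 2-{9-[3,4-bis(benzyloxy)phenyl]nonanoyl}-3,5-dihydroxycyclohex-2-en-1-one
Product: 17 (5S)-2-[9-(3,4-dihydroxyphenyl)nonanoyl]-3,5-dihydroxycyclohex-2-en-1-one (target)
Conditions: H2 (1 atm), 10% Pd/C, EtOAc–MeOH, rt; filter under argon
Reagents that add atoms: none
Why: Hydrogenolysis of the two aryl benzyl ethers on palladium; the chelated enol of the triketone and the unactivated secondary alcohol should not be reduced at 1 atm and room temperature. C5 is delivered as the equilibrating pair of enol tautomers, of which the drawn (5S) form is one.

## Compound list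

1 | methyl acetoacetate | CC(=O)CC(=O)OC | starting material
2 | methyl formate | COC=O | starting material
3 | methyl 3,5-dioxopentanoate (formed as enolate salt, used crude) | COC(=O)CC(=O)CC=O | intermediate
4 | 4-hydroxy-2H-pyran-2-one | O=C1C=C(O)C=CO1 | intermediate
5 | 4-[(tert-butyldimethylsilyl)oxy]-2H-pyran-2-one | O=C1C=C(O[Si](C)(C)C(C)(C)C)C=CO1 | intermediate
6 | 1,1-dimethoxyethene | C=C(OC)OC | starting material
7 | rac-(1R,4R)-5-[(tert-butyldimethylsilyl)oxy]-8,8-dimethoxy-2-oxabicyclo[2.2.2]oct-5-en-3-one (one enantiomer drawn) | O=C1O[C@@H]2CC(OC)(OC)[C@H]1C(O[Si](C)(C)C(C)(C)C)=C2 | intermediate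
8 | 8-bromooct-1-ene | C=CCCCCCCBr | starting material
9 | 4-bromo-1,2-bis(benzyloxy)benzene | Brc1ccc(OCc2ccccc2)c(OCc2ccccc2)c1 | starting material
10 | 9-(8-bromooctyl)-9-borabicyclo[3.3.1]nonane | BrCCCCCCCCB1C2CCCC1CCC2 | intermediate
11 | 1,2-bis(benzyloxy)-4-(8-bromooctyl)benzene | BrCCCCCCCCc1ccc(OCc2ccccc2)c(OCc2ccccc2)c1 | intermediate
12 | chloromagnesium alkoxide of rac-(1R,4R)-2-[(tert-butyldimethylsilyl)oxy]-4-hydroxy-N,6,6-trimethoxy-N-methylcyclohex-2-ene-1-carboxamide (one enantiomer drawn) | CON(C)C(=O)[C@@H]1C(O[Si](C)(C)C(C)(C)C)=C[C@H](O[Mg]Cl)CC1(OC)OC | intermediate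
13 | {8-[3,4-bis(benzyloxy)phenyl]octyl}magnesium bromide | Br[Mg]CCCCCCCCc1ccc(OCc2ccccc2)c(OCc2ccccc2)c1 | intermediate
14 | rac-9-[3,4-bis(benzyloxy)phenyl]-1-{(1S,4R)-2-[(tert-butyldimethylsilyl)oxy]-4-hydroxy-6,6-dimethoxycyclohex-2-en-1-yl}nonan-1-one (cis; one enantiomer drawn) | O=C(CCCCCCCCc1ccc(OCc2ccccc2)c(OCc2ccccc2)c1)[C@@H]1C(O[Si](C)(C)C(C)(C)C)=C[C@H](O)CC1(OC)OC | intermediate
15 | 9-[3,4-bis(benzyloxy)phenyl]-1-(4-hydroxy-2,2-dimethoxy-6-oxocyclohexyl)nonan-1-one (racemic; C1 epimers and enol forms) | O=C(CCCCCCCCc1ccc(OCc2ccccc2)c(OCc2ccccc2)c1)C1C(=O)CC(O)CC1(OC)OC | intermediate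
16 | 2-{9-[3,4-bis(benzyloxy)phenyl]nonanoyl}-3,5-dihydroxycyclohex-2-en-1-one ((5S) enol tautomer drawn; equilibrates with its mirror-image enol) | O=C(CCCCCCCCc1ccc(OCc2ccccc2)c(OCc2ccccc2)c1)C1=C(O)C[C@H](O)CC1=O | intermediate
17 | (5S)-2-[9-(3,4-dihydroxyphenyl)nonanoyl]-3,5-dihydroxycyclohex-2-en-1-one | O=C(CCCCCCCCc1ccc(O)c(O)c1)C1=C(O)C[C@H](O)CC1=O | target

## Step count and least certain steps

Total: 7 steps. Longest linear sequence: 6 steps (1, 2, 3, 5, 6, 7); step 4 makes the side chain.

**Step 3 (key step, the one step outside known chemistry).** The most likely failure is insufficient reactivity: the 4-oxygen donor raises the energy of the diene acceptor orbital, so 6 may oligomerize or add elsewhere before the cycloaddition occurs. The second is retro-[4+2] loss of carbon dioxide from the adduct on concentration, followed by loss of methanol and aromatization. Fallback with known chemistry, from 4 and returning at 7: bromination of the nucleophilic C3 with N-bromosuccinimide would give 3-bromo-4-hydroxy-2H-pyran-2-one F1. Silylation as in step 2 gives 3-bromo-4-[(tert-butyldimethylsilyl)oxy]-2H-pyran-2-one F2. This is a 3-bromo-2-pyranone, the class whose pressure-promoted cycloadditions with electron-rich alkenes to isolable bridged lactones are known, and with 6 it should give rac-4-bromo-5-[(tert-butyldimethylsilyl)oxy]-8,8-dimethoxy-2-oxabicyclo[2.2.2]oct-5-en-3-one F3. Radical debromination of the bridgehead bromide (n-Bu3SnH, Et3B, air, toluene, 0 °C) then gives 7.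

**Step 5.** The amide carbonyl of 12 is flanked by a ketal carbon and a silyloxy-bearing alkene carbon. Slow addition of 13 would leave time for α-deprotonation and β-elimination of methoxide; incomplete aminolysis would allow double addition to the lactone. Fallback, from 7 and returning at 15: aminolysis as before to 12, then trapping of the alkoxide with TESCl and imidazole gives rac-cis-2-[(tert-butyldimethylsilyl)oxy]-N,6,6-trimethoxy-N-methyl-4-[(triethylsilyl)oxy]cyclohex-2-ene-1-carboxamide F4. Reduction with i-Bu2AlH at −78 °C gives rac-cis-2-[(tert-butyldimethylsilyl)oxy]-6,6-dimethoxy-4-[(triethylsilyl)oxy]cyclohex-2-ene-1-carbaldehyde F5. Addition of 13 to this much less hindered carbonyl gives the carbinol 9-[3,4-bis(benzyloxy)phenyl]-1-{2-[(tert-butyldimethylsilyl)oxy]-6,6-dimethoxy-4-[(triethylsilyl)oxy]cyclohex-2-en-1-yl}nonan-1-ol F6. Dess–Martin oxidation buffered with pyridine gives the O-triethylsilyl ether of 14, 9-[3,4-bis(benzyloxy)phenyl]-1-{2-[(tert-butyldimethylsilyl)oxy]-6,6-dimethoxy-4-[(triethylsilyl)oxy]cyclohex-2-en-1-yl}nonan-1-one F7. Under the fluoride conditions of step 6 both silyl groups are lost and the route is rejoined at 15.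

**Step 6.** The risk is loss of water from C5, either by ionization of the allylic hydroxyl if acid reaches the material before desilylation is complete, or by β-elimination once the carbonyls are free. Either ends in irreversible aromatization to the acylresorcinol. Fallback, from 14 and returning at 16, with no mineral acid: K2CO3 in MeOH at 0 °C cleaves the silyl enol ether, and the enolate expels methoxide from the neighbouring ketal to give the isolable vinylogous ester 2-{9-[3,4-bis(benzyloxy)phenyl]nonanoyl}-5-hydroxy-3-methoxycyclohex-2-en-1-one F8. Aqueous LiOH in THF then exchanges methoxide for hydroxide by addition–elimination, the product being held as its unreactive triketone enolate, and acidification to pH 4 gives 16.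

**Step 4.** The primary bromide may be partly lost by hydrolysis or elimination under the warm aqueous base, or the alkylborane may be consumed by protodeboronation before transmetallation. Fallback, from 9 and returning at 11: magnesium insertion gives [3,4-bis(benzyloxy)phenyl]magnesium bromide F9, which is alkylated with an excess of 1,8-dibromooctane under Li2CuCl4 catalysis (copper-catalysed aryl–alkyl coupling) to give 11 directly.

## Further compounds

F1 | step 3 | 3-bromo-4-hydroxy-2H-pyran-2-one | O=C1OC=CC(O)=C1Br
F2 | step 3 | 3-bromo-4-[(tert-butyldimethylsilyl)oxy]-2H-pyran-2-one | O=C1OC=CC(O[Si](C)(C)C(C)(C)C)=C1Br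
F3 | step 3 | rac-4-bromo-5-[(tert-butyldimethylsilyl)oxy]-8,8-dimethoxy-2-oxabicyclo[2.2.2]oct-5-en-3-one (one enantiomer drawn) | O=C1O[C@@H]2CC(OC)(OC)[C@@]1(Br)C(O[Si](C)(C)C(C)(C)C)=C2
F4 | step 5 | rac-cis-2-[(tert-butyldimethylsilyl)oxy]-N,6,6-trimethoxy-N-methyl-4-[(triethylsilyl)oxy]cyclohex-2-ene-1-carboxamide (one enantiomer drawn) | CON(C)C(=O)[C@@H]1C(O[Si](C)(C)C(C)(C)C)=C[C@H](O[Si](CC)(CC)CC)CC1(OC)OC
F5 | step 5 | rac-cis-2-[(tert-butyldimethylsilyl)oxy]-6,6-dimethoxy-4-[(triethylsilyl)oxy]cyclohex-2-ene-1-carbaldehyde (one enantiomer drawn) | O=C[C@@H]1C(O[Si](C)(C)C(C)(C)C)=C[C@H](O[Si](CC)(CC)CC)CC1(OC)OC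
F6 | step 5 | 9-[3,4-bis(benzyloxy)phenyl]-1-{2-[(tert-butyldimethylsilyl)oxy]-6,6-dimethoxy-4-[(triethylsilyl)oxy]cyclohex-2-en-1-yl}nonan-1-ol (ring cis, racemic, carbinol epimers) | OC(CCCCCCCCc1ccc(OCc2ccccc2)c(OCc2ccccc2)c1)[C@@H]1C(O[Si](C)(C)C(C)(C)C)=C[C@H](O[Si](CC)(CC)CC)CC1(OC)OC
F7 | step 5 | 9-[3,4-bis(benzyloxy)phenyl]-1-{2-[(tert-butyldimethylsilyl)oxy]-6,6-dimethoxy-4-[(triethylsilyl)oxy]cyclohex-2-en-1-yl}nonan-1-one (ring cis, racemic, one enantiomer drawn) | O=C(CCCCCCCCc1ccc(OCc2ccccc2)c(OCc2ccccc2)c1)[C@@H]1C(O[Si](C)(C)C(C)(C)C)=C[C@H](O[Si](CC)(CC)CC)CC1(OC)OC
F8 | step 6 | 2-{9-[3,4-bis(benzyloxy)phenyl]nonanoyl}-5-hydroxy-3-methoxycyclohex-2-en-1-one (racemic) | COC1=C(C(=O)CCCCCCCCc2ccc(OCc3ccccc3)c(OCc3ccccc3)c2)C(=O)CC(O)C1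
F9 | step 4 | [3,4-bis(benzyloxy)phenyl]magnesium bromide | Br[Mg]c1ccc(OCc2ccccc2)c(OCc2ccccc2)c1
A1 | alternative 1 | S-ethyl (3S)-15-[3,4-bis(benzyloxy)phenyl]-3-[(tert-butyldimethylsilyl)oxy]-5,7-dioxopentadecanethioate | CCSC(=O)C[C@@H](O[Si](C)(C)C(C)(C)C)CC(=O)CC(=O)CCCCCCCCc1ccc(OCc2ccccc2)c(OCc2ccccc2)c1
A2 | alternative 1 | (5S)-2-{9-[3,4-bis(benzyloxy)phenyl]nonanoyl}-5-[(tert-butyldimethylsilyl)oxy]-3-hydroxycyclohex-2-en-1-one | O=C(CCCCCCCCc1ccc(OCc2ccccc2)c(OCc2ccccc2)c1)C1=C(O)C[C@H](O[Si](C)(C)C(C)(C)C)CC1=O
A3 | alternative 2 | (5S)-5-[(tert-butyldimethylsilyl)oxy]-2-iodo-3-methoxycyclohex-2-en-1-one | COC1=C(I)C(=O)C[C@@H](O[Si](C)(C)C(C)(C)C)C1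
A4 | alternative 2 | 9-{8-[3,4-bis(benzyloxy)phenyl]octyl}-9-borabicyclo[3.3.1]nonane | C(CCCCCCCc1ccc(OCc2ccccc2)c(OCc2ccccc2)c1)B1C2CCCC1CCC2
A5 | alternative 2 | (5S)-2-{9-[3,4-bis(benzyloxy)phenyl]nonanoyl}-5-[(tert-butyldimethylsilyl)oxy]-3-methoxycyclohex-2-en-1-one | COC1=C(C(=O)CCCCCCCCc2ccc(OCc3ccccc3)c(OCc3ccccc3)c2)C(=O)C[C@@H](O[Si](C)(C)C(C)(C)C)C1
A6 | alternative 3 | 2-(4-acetyl-3-{8-[3,4-bis(benzyloxy)phenyl]octyl}-1,2-oxazol-5-yl)acetaldehyde | CC(=O)c1c(CCCCCCCCc2ccc(OCc3ccccc3)c(OCc3ccccc3)c2)noc1CC=O
A7 | alternative 3 | (6S)-3-{8-[3,4-bis(benzyloxy)phenyl]octyl}-6-hydroxy-6,7-dihydro-1,2-benzoxazol-4(5H)-one | O[C@@H]1CC(=O)c2c(CCCCCCCCc3ccc(OCc4ccccc4)c(OCc4ccccc4)c3)noc2C1
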